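**Retrosynthetic overview**

- The route rests on the benzene ring C1–C6 of the target: hydroxyl on C1 and C3, the heptadecyl chain on C5 (all mutually meta), and bare CH at C2, C4 and C6. This ring is built from smaller pieces, not made by substitution of an arene.
- 20 ⇐ 19 ⇐ 18 by ester hydrolysis and O‑de‑ethylation. 18 ⇐ cyclobutenone 12 + ethoxyethyne 13 by a thermal benzannulation that makes arene bonds C1–C2, C3–C4 and C1–C6.
- 12 ⇐ terminal alkyne 8 + dichloroketene by [2+2] cycloaddition and dechlorination. The two alkyne carbons become arene C5 and C4; C1 and C6 come from the ketene.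
- 8 ⇐ (3S)‑nonadec‑4‑yn‑3‑ol 5 by alkyne zipper and pivaloylation. 5 ⇐ ynone 4 by asymmetric transfer hydrogenation. 4 ⇐ 1‑hexadecyne 1 + Weinreb amide 2.
- Ring order: the four‑membered ring first (step 5), then the benzene ring (step 7), which is the only ring of the target.

Key step: step 7

Remark: the given SMILES has the S configuration at the carbinol carbon. The (S,S)‑configured transfer‑hydrogenation catalyst is taken to give the S propargylic alcohol, by the usual model in which the alkynyl group takes the place of an aryl group.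

**Route**

Step 1
Reactants: 1 1‑hexadecyne; 2 N‑methoxy‑N‑methylpropanamide
Product: 4 nonadec‑4‑yn‑3‑one, via lithium hexadec‑1‑ynide 3 (not isolated)
Conditions: n‑BuLi, THF, −78 °C; then 2, −78 → 0 °C; aq. HCl (1 M)
Reagents that add atoms: none
Why: Weinreb ketone synthesis with a lithium acetylide: the chelated tetrahedral adduct collapses only on work‑up, so the reaction should stop at the ynone.

Step 2
Reactants: 4 nonadec‑4‑yn‑3‑one
Product: 5 (3S)‑nonadec‑4‑yn‑3‑ol
Conditions: Ru[(S,S)‑TsNCHPhCHPhNH](p‑cymene) (1 mol %), i‑PrOH, rt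
Reagents that add atoms: none
Why: Noyori asymmetric transfer hydrogenation of an alkynyl ketone: in the six‑membered hydride/proton transfer state the alkyne sits where an aryl group would, so the (S,S) ligand should set the S carbinol, and the triple bond is not reduced.

Step 3
Reactants: 5 (3S)‑nonadec‑4‑yn‑3‑ol
Product: 7 (3S)‑nonadec‑18‑yn‑3‑ol, via dipotassium alkoxide acetylide 6 (not isolated)
Conditions: KH, H2N(CH2)3NH2 (potassium 3‑aminopropylamide, 5 equiv), 0 °C → rt; then H2O
Reagents that add atoms: none
Why: Alkyne zipper reaction: propargyl/allenyl proton shuttling moves the triple bond down the chain until it is trapped as the terminal acetylide, and the adjacent alkoxide blocks deprotonation at C3, so the stereocentre should be kept.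

Step 4
Reactants: 7 (3S)‑nonadec‑18‑yn‑3‑ol
Product: 8 (3S)‑nonadec‑18‑yn‑3‑yl 2,2‑dimethylpropanoate
Conditions: PivCl, pyridine, DMAP (cat.), CH2Cl2, 0 °C → rt
Reagents that add atoms: pivaloyl chloride, CC(C)(C)C(Cl)=O
Why: DMAP‑catalysed O‑acylation with retention at the carbinol carbon; the hindered ester shields the hydroxyl from the acid chloride and ketenes of the later steps and is inert to zinc and heat.

Step 5
Reactants: 8 (3S)‑nonadec‑18‑yn‑3‑yl 2,2‑dimethylpropanoate; 9 trichloroacetyl chloride
Product: 11 (3S)‑17‑(4,4‑dichloro‑3‑oxocyclobut‑1‑en‑1‑yl)heptadecan‑3‑yl 2,2‑dimethylpropanoate, via dichloroketene 10 (not isolated)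
Conditions: Zn(Cu) couple, Et2O–DME, rt, slow addition of 9
Reagents that add atoms: none
Why: Ketene–alkyne [2+2] cycloaddition: the electrophilic carbonyl carbon of dichloroketene bonds to the terminal alkyne CH, which places the chain at C3 of the cyclobutenone, and DME ties up the ZnCl2 that would otherwise polymerise the ketene.

Step 6
Reactants: 11 (3S)‑17‑(4,4‑dichloro‑3‑oxocyclobut‑1‑en‑1‑yl)heptadecan‑3‑yl 2,2‑dimethylpropanoate
Product: 12 (3S)‑17‑(3‑oxocyclobut‑1‑en‑1‑yl)heptadecan‑3‑yl 2,2‑dimethylpropanoate
Conditions: Zn dust, AcOH, TMEDA, EtOH, 0 °C → rt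
Reagents that add atoms: none
Why: Reductive dechlorination of an α,α‑dichloroketone through zinc enolates that are protonated by acetic acid; the amine‑buffered medium should spare the sensitive cyclobutenone and the ester.

Step 7
Reactants: 12 (3S)‑17‑(3‑oxocyclobut‑1‑en‑1‑yl)heptadecan‑3‑yl 2,2‑dimethylpropanoate; 13 ethoxyethyne
Product: 18 (3S)‑17‑(3‑ethoxy‑5‑hydroxyphenyl)heptadecan‑3‑yl 2,2‑dimethylpropanoate, via vinylketene 14 (not isolated), via 4‑alkenyl‑3‑ethoxycyclobutenone 15 (not isolated), via dienylketene 16 (not isolated), via cyclohexa‑2,4‑dienone 17 (not isolated)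
Conditions: 13 (3 equiv, hexanes solution), toluene, 80 °C, sealed tube, argon
Reagents that add atoms: none
Why: Heat opens 12 reversibly (4π electrocyclic) to vinylketene 14, whose ketene C=C adds the electron‑rich ynol ether in a [2+2] cycloaddition to give 15; a second 4π opening gives dienylketene 16, which closes to dienone 17 and tautomerises to the phenol. This is the Danheiser benzannulation of cyclobutenones with alkoxyalkynes, applied to a 3‑alkylcyclobutenone as in the parent cases. The benzene ring is closed by the 6π electrocyclisation of 16, which remakes the bond between the former carbonyl carbon and former C4 of 12 (arene C1–C6) after the [2+2] step has made C1–C2 and C3–C4. No stereocentre is created: the sp3 ring carbon of 15 is lost on ring opening, and the carbinol centre sits at the far end of a fourteen‑methylene tether as a pivalate, untouched by neutral heating. The one selectivity needed is the orientation of the [2+2] step, and polarity secures it: the electrophilic ketene carbon joins the nucleophilic CH terminus of 13, so ethoxy lands meta to the new hydroxyl and the chain takes C5. Excess 13 in a closed vessel offsets its volatility and should keep capture of 14 faster than its dimerisation.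

Step 8
Reactants: 18 (3S)‑17‑(3‑ethoxy‑5‑hydroxyphenyl)heptadecan‑3‑yl 2,2‑dimethylpropanoate
Product: 19 (3S)‑17‑(3,5‑dihydroxyphenyl)heptadecan‑3‑yl 2,2‑dimethylpropanoate
Conditions: BBr3 (3.5 equiv), CH2Cl2, −78 → 0 °C; then H2O
Reagents that add atoms: none
Why: Lewis‑acid O‑dealkylation: boron binds the aryl ether oxygen and bromide attacks the primary ethyl carbon (SN2), while the hindered secondary pivalate is a poorer donor and a poorer SN2 site at or below 0 °C, so the C3–O bond and its configuration should survive.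

Step 9
Reactants: 19 (3S)‑17‑(3,5‑dihydroxyphenyl)heptadecan‑3‑yl 2,2‑dimethylpropanoate
Product: 20 hansfordiol C (5‑[(15S)‑15‑hydroxyheptadecyl]benzene‑1,3‑diol)
Conditions: KOH, MeOH–H2O, 65 °C, argon; then aq. HCl
Reagents that add atoms: none
Why: Saponification by acyl–oxygen cleavage leaves the C3–O bond intact, so the S configuration is retained, and exclusion of air protects the electron‑rich resorcinol dianion.

**Compound list**

1 | 1‑hexadecyne | CCCCCCCCCCCCCCC#C | starting material
2 | N‑methoxy‑N‑methylpropanamide | CCC(=O)N(C)OC | starting material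
3 | lithium hexadec‑1‑ynide | [Li]C#CCCCCCCCCCCCCCC | intermediate
4 | nonadec‑4‑yn‑3‑one | CCC(=O)C#CCCCCCCCCCCCCCC | intermediate
5 | (3S)‑nonadec‑4‑yn‑3‑ol | CC[C@H](O)C#CCCCCCCCCCCCCCC | intermediate
6 | dipotassium salt of 7 (C3 alkoxide, C19 acetylide) | [K+].[K+].CC[C@H]([O-])CCCCCCCCCCCCCCC#[C-] | intermediate
7 | (3S)‑nonadec‑18‑yn‑3‑ol | CC[C@H](O)CCCCCCCCCCCCCCC#C | intermediate
8 | (3S)‑nonadec‑18‑yn‑3‑yl 2,2‑dimethylpropanoate | CC[C@H](OC(=O)C(C)(C)C)CCCCCCCCCCCCCCC#C | intermediate
9 | trichloroacetyl chloride | ClC(Cl)(Cl)C(Cl)=O | starting material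
10 | dichloroketene | ClC(Cl)=C=O | intermediate
11 | (3S)‑17‑(4,4‑dichloro‑3‑oxocyclobut‑1‑en‑1‑yl)heptadecan‑3‑yl 2,2‑dimethylpropanoate | CC[C@H](OC(=O)C(C)(C)C)CCCCCCCCCCCCCCC1=CC(=O)C1(Cl)Cl | intermediate
12 | (3S)‑17‑(3‑oxocyclobut‑1‑en‑1‑yl)heptadecan‑3‑yl 2,2‑dimethylpropanoate | CC[C@H](OC(=O)C(C)(C)C)CCCCCCCCCCCCCCC1=CC(=O)C1 | intermediate
13 | ethoxyethyne | CCOC#C | starting material
14 | vinylketene, (3S)‑18‑methylidene‑20‑oxoicos‑19‑en‑3‑yl 2,2‑dimethylpropanoate | CC[C@H](OC(=O)C(C)(C)C)CCCCCCCCCCCCCCC(=C)C=C=O | intermediate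
15 | (3S)‑18‑(2‑ethoxy‑4‑oxocyclobut‑2‑en‑1‑yl)nonadec‑18‑en‑3‑yl 2,2‑dimethylpropanoate (ring CH epimers, centre lost in the next event) | CC[C@H](OC(=O)C(C)(C)C)CCCCCCCCCCCCCCC(=C)C1C(=O)C=C1OCC | intermediate
16 | dienylketene, (3S,19E)‑20‑ethoxy‑18‑methylidene‑22‑oxodocosa‑19,21‑dien‑3‑yl 2,2‑dimethylpropanoate | CC[C@H](OC(=O)C(C)(C)C)CCCCCCCCCCCCCCC(=C)/C=C(/OCC)C=C=O | intermediate
17 | (3S)‑17‑(3‑ethoxy‑5‑oxocyclohexa‑1,3‑dien‑1‑yl)heptadecan‑3‑yl 2,2‑dimethylpropanoate | CC[C@H](OC(=O)C(C)(C)C)CCCCCCCCCCCCCCC1=CC(OCC)=CC(=O)C1 | intermediate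
18 | (3S)‑17‑(3‑ethoxy‑5‑hydroxyphenyl)heptadecan‑3‑yl 2,2‑dimethylpropanoate | CC[C@H](OC(=O)C(C)(C)C)CCCCCCCCCCCCCCc1cc(O)cc(OCC)c1 | intermediate
19 | (3S)‑17‑(3,5‑dihydroxyphenyl)heptadecan‑3‑yl 2,2‑dimethylpropanoate | CC[C@H](OC(=O)C(C)(C)C)CCCCCCCCCCCCCCc1cc(O)cc(O)c1 | intermediate
20 | hansfordiol C, 5‑[(15S)‑15‑hydroxyheptadecyl]benzene‑1,3‑diol | CC[C@H](O)CCCCCCCCCCCCCCc1cc(O)cc(O)c1 | target

**Summary**

Total step count: 9. Longest linear sequence: 9 steps, from 1‑hexadecyne 1 to 20.

Steps most likely to fail: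

1. Step 7. The volatile ynol ether may be lost or may fragment thermally before it captures the vinylketene. The vinylketene may instead dimerise or acylate the product phenol, so the cascade stalls short of the arene. The fallback replaces the pericyclic ring construction by an anionic one; it sets out from alkyne 8 and returns at 20. Lithiation of 8 (n‑BuLi, THF, −78 °C) and acylation with N‑methoxy‑N‑methylacetamide should give the methyl ynone (3S)‑20‑oxohenicos‑18‑yn‑3‑yl 2,2‑dimethylpropanoate F1. Dimethyl malonate with NaOMe in MeOH at 65 °C should add to the chain‑bearing alkyne carbon and close by Claisen condensation of the methyl ketone onto one ester (Michael–Claisen annulation). This would give the β‑resorcylate methyl 2,4‑dihydroxy‑6‑[(15S)‑15‑(2,2‑dimethylpropanoyloxy)heptadecyl]benzoate F2, in which the two alkyne carbons are again ring carbons. KOH in aqueous methanol at reflux, then acidification and warming, should hydrolyse both esters and decarboxylate the β‑resorcylic acid to 20. Partial loss of the pivalate during the annulation would not matter, since the last operation removes it.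

2. Step 5. Dichloroketene may oligomerise under ZnCl2 faster than the unactivated alkyne captures it, and the dichlorocyclobutenone may degrade on work‑up. The fallback sets out from 8 and returns at 12, bypassing 11. The keteniminium triflate made from N,N‑dimethylacetamide, Tf2O and 2,4,6‑collidine in 1,2‑dichloroethane at reflux should undergo [2+2] cycloaddition with the terminal alkyne, the iminium carbon bonding to the alkyne CH. The resulting cyclobuteniminium salt, N‑[3‑[(15S)‑15‑(2,2‑dimethylpropanoyloxy)heptadecyl]cyclobut‑2‑en‑1‑ylidene]‑N‑methylmethanaminium triflate F3, would be hydrolysed with aqueous NaHCO3 to 12.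

3. Step 8. The boron halide may activate the ester carbonyl, leading to ionisation or bromide substitution at C3 and erosion of the carbinol configuration. De‑ethylation may also stay incomplete at the temperatures where the ester is safe. The fallback reverses the order of unmasking and changes the dealkylation mechanism; it sets out from 18 and returns at 20. KOH in MeOH–H2O at 65 °C should first give (3S)‑17‑(3‑ethoxy‑5‑hydroxyphenyl)heptadecan‑3‑ol F4, so that no ester meets a Lewis acid. The hard acid/soft nucleophile pair AlCl3/EtSH (CH2Cl2, 0 °C → rt) should then remove the ethyl group by thiol attack on the ethyl carbon of the aluminium‑bound aryl ether. The secondary aluminium alkoxide does not ionise, so 20 should result.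

**Further compounds**

F1 | step 7 | (3S)‑20‑oxohenicos‑18‑yn‑3‑yl 2,2‑dimethylpropanoate | CC[C@H](OC(=O)C(C)(C)C)CCCCCCCCCCCCCCC#CC(C)=O
F2 | step 7 | methyl 2,4‑dihydroxy‑6‑[(15S)‑15‑(2,2‑dimethylpropanoyloxy)heptadecyl]benzoate | CC[C@H](OC(=O)C(C)(C)C)CCCCCCCCCCCCCCc1cc(O)cc(O)c1C(=O)OC
F3 | step 5 | N‑[3‑[(15S)‑15‑(2,2‑dimethylpropanoyloxy)heptadecyl]cyclobut‑2‑en‑1‑ylidene]‑N‑methylmethanaminium trifluoromethanesulfonate | CC[C@H](OC(=O)C(C)(C)C)CCCCCCCCCCCCCCC1=CC(=[N+](C)C)C1.[O-]S(=O)(=O)C(F)(F)F
F4 | step 8 | (3S)‑17‑(3‑ethoxy‑5‑hydroxyphenyl)heptadecan‑3‑ol | CC[C@H](O)CCCCCCCCCCCCCCc1cc(O)cc(OCC)c1
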